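Atom labels used throughout: rings A/B are the acetyl-bearing chromene (O1, C2, C3, C4, C4a, C5–C8, C8a), C* is the stereocentre on C3, and rings C/D are the dimethoxychromene (primed numbers, C6' bonded to C*).

## The problem

The target 15 consists of two 2,2-dimethyl-2H-chromenes joined through one CH(CH3) carbon, C*, which is bonded to C3 of ring B and to C6' of ring C. C* (S) is the only stereocentre, so nothing in the molecule can direct it and a chiral catalyst has to set it. It is a tertiary C–H that is both allylic (to C3=C4) and benzylic (to ring C), so once set it must be kept away from strong base, strong acid and alkene-isomerising metal hydrides. C* sits between a fully substituted alkene carbon next to the quaternary C2 and an aryl carbon flanked by two methoxy groups, so every bond to it is made in a crowded place. Ring A is pentasubstituted, and the carbon that becomes C4 has to be placed on the one ring position between O1 and the 5-hydroxyl, not on C8. The groups that limit the choice of reagents are the two electron-rich chromene alkenes (acid, electrophiles, hydrogenation), the hydrogen-bonded ortho-hydroxyacetophenone with its enolisable ketone, and, in the intermediates, tertiary aryl propargyl ethers that undergo Claisen rearrangement well above 100 °C. The enabling feature is in ring B (O1, C2, C3, C4, C4a, C8a): the C3=C4 alkene and the C*–CH3 bond are 1,3-related, so ring B with its side chain is one hydrogenation away from a 3-(1-arylvinyl)chromene. That diene is what exo ring-closing enyne metathesis leaves when a vinyl group on C4a meets an aryl alkyne hung on O1 through C2.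

## Retrosynthesis

**Ring D last (15 ⇒ 12 + 13).** The O1'–C2' and C4'–C4a' bonds are cut, which leads to the phenol 12 and 3-methylbut-2-enal 13, joined in the forward direction through the ortho-quinone methide 14. Ring D carries the most accessible alkene of the target, a cis-disubstituted styrene. Bringing it in after the metathesis and the hydrogenation removes it as a competitor in both. The two carbons ortho to the ring-C hydroxyl of 12 are equivalent by rotation about the aryl–C* bond, so the annulation has no regiochemical choice. The ring-A hydroxyl has no free ortho carbon. The forward step must be mild enough to leave C*–H alone.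

**The stereocentre (12 ⇒ 11 ⇒ 10).** The silyl ether 11 is the protected form of 12. Cutting the C*–H bond of 11 leads to the diene 10, whose 1,1-disubstituted alkene carries the future methyl carbon. Setting C* by adding hydrogen avoids an asymmetric C–C coupling at a carbon flanked by two ortho methoxy groups. The forward reaction must reduce the terminal alkene and not the C3=C4 bond, and must choose one face under catalyst control.

**Key disconnection (10 ⇒ 9).** The C3=C4 bond and the C*=CH2 bond are exchanged for a styrene on C4a and the C≡C bond of an aryl alkyne: 10 is an isomer of the enyne 9. The neighbouring cut, C3–C*, would need a 3-metalated or 3-halogenated chromene and a hindered 1-arylvinyl partner, each a synthesis of its own. The enyne cut removes ring B and the diene at once and turns the quaternary C2 into a propargylic ether carbon that comes from a commodity chloride. The forward step must close in the exo mode and turn over a crowded carbene at C*.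

**The styrene (9 ⇒ 8 ⇒ 6).** The vinyl group is traced to the aldehyde 8 by methylenation, and the C4–C4a bond of 8 is cut to give 6. The forward formylation passes through the hydroxymethyl compound 7 in the flask. Halogenation followed by cross-coupling was the neighbour considered; electrophilic halogen would attack the electron-rich ring C and the alkyne of 6. Magnesium-mediated formylation reacts only ortho to a free phenol, and in 6 the only such carbon is the one between the two oxygens.

**Joining the halves (6 ⇒ 3 + 5).** The C(sp)–C(aryl) bond is cut to the terminal alkyne 3 and the aryl bromide 5. This is the convergent step and is placed early, on simple materials.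

**Starting materials (3 ⇒ 1 + 2; 5 ⇒ 4).** The ether 3 comes from the acetophenone 1 and the propargylic chloride 2 by selective alkylation of the hydroxyl that is not hydrogen-bonded. The bromide 5 is the triisopropylsilyl ether of the bromophenol 4. The triisopropylsilyl group is preferred to a smaller silyl group because it must survive amine bases, magnesium salts at 65 °C and a phosphorus ylide before fluoride removes it.

## Roads not taken

**Alternative 1:** hydroacylation. The C3–C4 bond is cut as an acyl–carbon bond. In the forward step the aldehyde C–H of the salicylaldehyde ether A2 adds across its Z trisubstituted alkene under [Rh(cod)Cl]2, AgBF4 and a chiral bisphosphine, giving the chroman-4-one A1.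
- Merits: ring closure and the C*–H bond come from one asymmetric step, ring D is carried from the start, and no diene has to be reduced selectively. In the way C* is set this road is at least as secure as the chosen one.
- Weak points: the alkene is trisubstituted and attached to a quaternary carbon, a poor hydroacylation substrate, and decarbonylation competes. Closure to the six-membered ketone has to win over the seven-membered mode. The Z alkene of A2, with the two large groups cis, is itself hard to make. After the key step the C4 ketone must be reduced and dehydrated and the nitrile turned into the acetyl group, so the C3 stereocentre is made only to be destroyed.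
- Comparison: the chosen plan answers with a redox-neutral ring closure that delivers C3=C4 at the right oxidation level and keeps the acetyl group throughout.

**Alternative 2:** arylative cyclisation. The C*–C6' and C3–C4 bonds are cut. In the forward step the boronic acid A5 adds across the alkyne of the alkynal A4 under [Rh(OH)(cod)]2 and a chiral bisphosphine, and the alkenylrhodium closes onto the aldehyde to give the allylic alcohol A3. A reductive allylic transposition would then move the alkene to C3=C4 and deliver hydrogen to C*.
- Merits: this is the most convergent road. Both halves are joined and ring B is closed in one step, ring D is already present, and fewer steps follow. In step count it is as good as or better than the chosen plan.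
- Weak points: A5 has two ortho methoxy groups, so transmetalation is slow and protodeboronation likely. The transposition needs a substitution at a hindered alcohol that is benzylic to an electron-rich ring and allylic. Ionisation there would lose the stereochemical information that the key step created, and the transfer to C* depends on one conformation of the rearrangement.
- Comparison: the chosen plan makes every carbon–carbon bond before the key step by a standard coupling and sets C* directly in one catalytic step, without a two-stage transfer through an ionisable centre.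

**Alternative 3:** Prins annulation. The O1–C2 and C2–C3 bonds are cut. In the forward step the (E)-2-hydroxystyrene A7, which already carries C*, reacts with the acetone acetal A8 under BF3·OEt2. Oxygen and C3 both bond to the acetone carbon and proton loss gives the chromene A6.
- Merits: ring B comes from the cheapest possible building block, C* is set earlier on an open-chain fragment, and no diene hydrogenation is needed. If the annulation worked cleanly, this road would avoid the least certain step of the chosen plan.
- Weak points: the benzylic cation at C4 is next to C3, which bears the allylic, benzylic C*–H. A hydride shift or proton loss towards C* would erase the stereocentre. Electron-rich hydroxystyrenes oligomerise under Lewis acids, two phenols flank the alkene, and this closure with a ketone acetal has little precedent.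
- Comparison: the chosen plan keeps C* out of every acidic or cationic step and creates it only after ring B exists.

Key step: step 6

Assumption on supply: 1 and 4 are taken as purchasable.
Assumption on stereochemistry: the ligand enantiomer written in step 7 is a working choice; the sense of induction is to be fixed in the first experiment, and the other enantiomer of the ligand is used if it is the one that gives S.

## Route

Step 1
Reactants: 1 acetophenone 2,4-dihydroxy-6-methoxyacetophenone; 2 propargylic chloride 3-chloro-3-methylbut-1-yne
Product: 3 aryl propargyl ether 1-[2-hydroxy-6-methoxy-4-(2-methylbut-3-yn-2-yloxy)phenyl]ethanone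
Conditions: K2CO3, KI, CuCl2·2H2O (cat.), acetone, 50 °C
Reagents that add atoms: none
Why: Copper-catalysed propargylic O-alkylation of a phenol by a tertiary propargylic chloride; the 4-hydroxyl is free and the more acidic one, whereas the 2-hydroxyl is held in a hydrogen bond to the acetyl group and stays unalkylated. 50 °C is far below the temperature of Claisen rearrangement of the ether.

Step 2
Reactants: 4 bromophenol 4-bromo-3,5-dimethoxyphenol
Product: 5 silyl ether (4-bromo-3,5-dimethoxyphenoxy)tri(propan-2-yl)silane
Conditions: i-Pr3SiCl, imidazole, DMF, rt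
Reagents that add atoms: triisopropylsilyl chloride, CC(C)[Si](Cl)(C(C)C)C(C)C
Why: Standard silylation of a phenol; the bulky silyl group is chosen to survive steps 3 to 7.

Step 3
Reactants: 3 aryl propargyl ether; 5 aryl bromide
Product: 6 diaryl alkyne 1-{4-[(4-{2,6-dimethoxy-4-[tri(propan-2-yl)silyloxy]phenyl}-2-methylbut-3-yn-2-yl)oxy]-2-hydroxy-6-methoxyphenyl}ethanone
Conditions: PdCl2(PhCN)2 (3 mol%), [HP(t-Bu)3]BF4 (6 mol%), CuI (2 mol%), i-Pr2NH, 1,4-dioxane, rt to 45 °C
Reagents that add atoms: none
Why: Sonogashira coupling; the bulky electron-rich phosphine allows oxidative addition of the electron-rich, di-ortho-substituted bromide near room temperature, so the propargyl ether is not heated. The hydrogen-bonded phenol and the ketone are inert to the amine base.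

Step 4
Reactants: 6 diaryl alkyne
Product: 8 salicylaldehyde 3-acetyl-6-[(4-{2,6-dimethoxy-4-[tri(propan-2-yl)silyloxy]phenyl}-2-methylbut-3-yn-2-yl)oxy]-2-hydroxy-4-methoxybenzaldehyde, via hydroxymethylphenol 7 (not isolated)
Conditions: MgCl2, Et3N, (CH2O)n, THF, 65 °C; aq. NH4Cl work-up
Reagents that add atoms: paraformaldehyde (reacts as formaldehyde), C=O
Why: Magnesium-mediated ortho-formylation of a phenol (Casnati–Skattebøl reaction): the magnesium phenoxide delivers formaldehyde to the only unsubstituted carbon ortho to the free hydroxyl, the one between the two oxygens, giving 7, whose alkoxide passes a hydride to a second formaldehyde (Oppenauer-type) to give 8. Ring C has no free phenol and the other ring-A C–H is not ortho to one, so neither reacts.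

Step 5
Reactants: 8 salicylaldehyde
Product: 9 enyne 1-{4-[(4-{2,6-dimethoxy-4-[tri(propan-2-yl)silyloxy]phenyl}-2-methylbut-3-yn-2-yl)oxy]-3-ethenyl-2-hydroxy-6-methoxyphenyl}ethanone
Conditions: Ph3PCH3Br (3.2 equiv), NaN(SiMe3)2 (3.0 equiv), THF, 0 °C; then 8, 0 °C to rt; aq. NH4Cl
Reagents that add atoms: methyltriphenylphosphonium bromide, C[P+](c1ccccc1)(c1ccccc1)c1ccccc1.[Br-]
Why: Wittig methylenation of a salicylaldehyde with excess ylide, the first equivalent only deprotonating the phenol; the aldehyde reacts, whereas the acetyl group is flanked by two ortho substituents and conjugated with the phenoxide and does not. The non-nucleophilic amide base leaves the aryl silyl ether intact.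

Step 6
Reactants: 9 enyne
Product: 10 diene 1-[3-(1-{2,6-dimethoxy-4-[tri(propan-2-yl)silyloxy]phenyl}ethenyl)-5-hydroxy-7-methoxy-2,2-dimethyl-2H-chromen-6-yl]ethanone
Conditions: RuCl2(H2IMes)(=CH-C6H4-2-O-i-Pr) (second-generation Hoveyda–Grubbs catalyst, 10 mol% in two portions), ethylene (1 atm), toluene (5 mM), 80 °C
Reagents that add atoms: ethylene, C=C
Why: Ruthenium-catalysed ring-closing enyne metathesis of a 1,7-enyne under ethylene, the reaction type by which 2-(propargyloxy)styrenes give 3-vinyl-2H-chromenes. The catalyst enters at the styrene to give Ru=C4H–aryl, a chelate through the O1 ether oxygen that opens on heating; [2+2] addition to the alkyne, with C4 bonding to the alkyne carbon on C2, gives a ruthenacyclobutene that opens to the C3=C4 bond and a vinylcarbene at C*, and ethylene turns this carbene into C*=CH2 and returns Ru=CH2. Ethylene only exchanges methylene units with the styrene terminus, so 10 is an isomer of 9. Ring B closes in the exo mode as a six-membered ring, helped by the gem-dimethyl group on C2; the endo mode would give a seven-membered ring and is disfavoured at this tether length. No stereocentre forms. The step needs exo closure, which the 1,7-enyne tether secures, and turnover of the crowded carbene next to the 2,6-dimethoxyaryl group, which the small ethylene partner and high dilution secure while also suppressing oligomerisation. If Ru=CH2 adds to the alkyne first, the resulting buta-1,3-diene closes onto the styrene by ordinary ring-closing metathesis to the same product, so both pathways converge on 10. The hydrogen-bonded phenol, the ketone and the silyl ether do not bind the catalyst, and 80 °C is below the Claisen temperature of the aryl propargyl ether.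

Step 7
Reactants: 10 diene
Product: 11 silyl ether 1-{3-[(1S)-1-{2,6-dimethoxy-4-[tri(propan-2-yl)silyloxy]phenyl}ethyl]-5-hydroxy-7-methoxy-2,2-dimethyl-2H-chromen-6-yl}ethanone
Conditions: [Ir(cod)(L*)]BArF (2 mol%; L* = (4S,5S)-ThrePHOX, a threonine-derived phosphinite–oxazoline; BArF = tetrakis[3,5-bis(trifluoromethyl)phenyl]borate), H2 (1 bar), CH2Cl2, 0 °C
Reagents that add atoms: none
Why: Iridium-catalysed asymmetric hydrogenation of an unfunctionalised 1,1-disubstituted aryl alkene with a chiral P,N ligand; C* is set by the catalyst, which tells the alkene faces apart because the perpendicular 2,6-dimethoxyaryl group and the flat chromenyl group differ strongly in shape, and the ligand enantiomer is the one that delivers hydrogen to the face giving S. At 1 bar the terminal alkene should react much faster than the C3=C4 bond, which is fully substituted at C3 and lies between the quaternary C2 and C*; strain against the C2 methyl groups twists the diene and disfavours 1,4-addition. The terminal alkene has no allylic hydrogen, so the isomerisation that often erodes selectivity in this alkene class cannot occur.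

Step 8
Reactants: 11 silyl ether
Product: 12 phenol 1-{5-hydroxy-3-[(1S)-1-(4-hydroxy-2,6-dimethoxyphenyl)ethyl]-7-methoxy-2,2-dimethyl-2H-chromen-6-yl}ethanone
Conditions: Bu4NF, AcOH (1.2 equiv each), THF, 0 °C
Reagents that add atoms: none
Why: Fluoride cleavage of an aryl silyl ether; acetic acid buffers the medium so that the allylic, benzylic C*–H is not exposed to a basic phenoxide–fluoride mixture.

Step 9
Reactants: 12 phenol; 13 enal 3-methylbut-2-enal
Product: 15 target 1-{3-[(1S)-1-(5,7-dimethoxy-2,2-dimethyl-2H-chromen-6-yl)ethyl]-5-hydroxy-7-methoxy-2,2-dimethyl-2H-chromen-6-yl}ethanone, via ortho-quinone methide 14 (not isolated)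
Conditions: 13 (3 equiv), ethylenediammonium diacetate (20 mol%), toluene, 100 °C
Reagents that add atoms: none
Why: Amine-salt-catalysed phenol–enal annulation: Knoevenagel-type condensation at the carbon ortho to the ring-C hydroxyl gives 14, which closes by oxa-6π electrocyclisation. The two ortho carbons are equivalent by rotation about the aryl–C* bond and the ring-A hydroxyl has no free ortho carbon, so one chromene results. The weakly acidic buffer does not touch C*–H, so the S configuration is kept.

## Compound list

1 | 2,4-dihydroxy-6-methoxyacetophenone | CC(=O)c1c(O)cc(O)cc1OC | starting material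
2 | 3-chloro-3-methylbut-1-yne | CC(C)(Cl)C#C | starting material
3 | 1-[2-hydroxy-6-methoxy-4-(2-methylbut-3-yn-2-yloxy)phenyl]ethanone | COc1cc(OC(C)(C)C#C)cc(O)c1C(C)=O | intermediate
4 | 4-bromo-3,5-dimethoxyphenol | COc1cc(O)cc(OC)c1Br | starting material
5 | (4-bromo-3,5-dimethoxyphenoxy)tri(propan-2-yl)silane | COc1cc(O[Si](C(C)C)(C(C)C)C(C)C)cc(OC)c1Br | intermediate
6 | 1-{4-[(4-{2,6-dimethoxy-4-[tri(propan-2-yl)silyloxy]phenyl}-2-methylbut-3-yn-2-yl)oxy]-2-hydroxy-6-methoxyphenyl}ethanone | COc1cc(OC(C)(C)C#Cc2c(OC)cc(O[Si](C(C)C)(C(C)C)C(C)C)cc2OC)cc(O)c1C(C)=O | intermediate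
7 | 1-{4-[(4-{2,6-dimethoxy-4-[tri(propan-2-yl)silyloxy]phenyl}-2-methylbut-3-yn-2-yl)oxy]-2-hydroxy-3-(hydroxymethyl)-6-methoxyphenyl}ethanone | COc1cc(OC(C)(C)C#Cc2c(OC)cc(O[Si](C(C)C)(C(C)C)C(C)C)cc2OC)c(CO)c(O)c1C(C)=O | intermediate (formed in the flask, not isolated)
8 | 3-acetyl-6-[(4-{2,6-dimethoxy-4-[tri(propan-2-yl)silyloxy]phenyl}-2-methylbut-3-yn-2-yl)oxy]-2-hydroxy-4-methoxybenzaldehyde | COc1cc(OC(C)(C)C#Cc2c(OC)cc(O[Si](C(C)C)(C(C)C)C(C)C)cc2OC)c(C=O)c(O)c1C(C)=O | intermediate
9 | 1-{4-[(4-{2,6-dimethoxy-4-[tri(propan-2-yl)silyloxy]phenyl}-2-methylbut-3-yn-2-yl)oxy]-3-ethenyl-2-hydroxy-6-methoxyphenyl}ethanone | COc1cc(OC(C)(C)C#Cc2c(OC)cc(O[Si](C(C)C)(C(C)C)C(C)C)cc2OC)c(C=C)c(O)c1C(C)=O | intermediate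
10 | 1-[3-(1-{2,6-dimethoxy-4-[tri(propan-2-yl)silyloxy]phenyl}ethenyl)-5-hydroxy-7-methoxy-2,2-dimethyl-2H-chromen-6-yl]ethanone | COc1cc2c(c(O)c1C(C)=O)C=C(C(=C)c1c(OC)cc(O[Si](C(C)C)(C(C)C)C(C)C)cc1OC)C(C)(C)O2 | intermediate
11 | 1-{3-[(1S)-1-{2,6-dimethoxy-4-[tri(propan-2-yl)silyloxy]phenyl}ethyl]-5-hydroxy-7-methoxy-2,2-dimethyl-2H-chromen-6-yl}ethanone | COc1cc2c(c(O)c1C(C)=O)C=C([C@H](C)c1c(OC)cc(O[Si](C(C)C)(C(C)C)C(C)C)cc1OC)C(C)(C)O2 | intermediate
12 | 1-{5-hydroxy-3-[(1S)-1-(4-hydroxy-2,6-dimethoxyphenyl)ethyl]-7-methoxy-2,2-dimethyl-2H-chromen-6-yl}ethanone | COc1cc2c(c(O)c1C(C)=O)C=C([C@H](C)c1c(OC)cc(O)cc1OC)C(C)(C)O2 | intermediate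
13 | 3-methylbut-2-enal | CC(C)=CC=O | starting material
14 | 1-{3-[(1S)-1-[(3Z)-2,6-dimethoxy-3-(3-methylbut-2-en-1-ylidene)-4-oxocyclohexa-1,5-dien-1-yl]ethyl]-5-hydroxy-7-methoxy-2,2-dimethyl-2H-chromen-6-yl}ethanone | COc1cc2c(c(O)c1C(C)=O)C=C([C@H](C)C1=C(OC)/C(=C/C=C(C)C)C(=O)C=C1OC)C(C)(C)O2 | intermediate (formed in the flask, not isolated)
15 | 1-{3-[(1S)-1-(5,7-dimethoxy-2,2-dimethyl-2H-chromen-6-yl)ethyl]-5-hydroxy-7-methoxy-2,2-dimethyl-2H-chromen-6-yl}ethanone | COc1cc2c(c(O)c1C(C)=O)C=C([C@H](C)c1c(OC)cc3c(c1OC)C=CC(C)(C)O3)C(C)(C)O2 | target

## Step count and risks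

Total: 9 steps. Longest linear sequence: 8 steps (1 to 15 through steps 1, 3, 4, 5, 6, 7, 8 and 9).

**Step 6 (key step).** The ruthenium carbene may fail to add to an alkyne that is flanked by a quaternary carbon on one side and a di-ortho-substituted arene on the other. The catalyst may also rest as the chelated ortho-alkoxybenzylidene formed from the styrene, so the enyne is recovered or only exchanges with ethylene without closing.
Fallback: set out from the aldehyde 8 and close ring B without ruthenium.
- FeCl3-catalysed intramolecular alkyne–aldehyde metathesis (MeCN, rt) should transfer the aldehyde oxygen to the distal alkyne carbon and give the 3-aroylchromene 1-[3-{2,6-dimethoxy-4-[tri(propan-2-yl)silyloxy]benzoyl}-5-hydroxy-7-methoxy-2,2-dimethyl-2H-chromen-6-yl]ethanone F1.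
- Excess MeMgBr (THF, −20 to 0 °C) would add to the non-enolisable aroyl ketone, the acetyl group being masked as its magnesium phenoxide chelate. This gives the tertiary alcohol 1-[3-(1-{2,6-dimethoxy-4-[tri(propan-2-yl)silyloxy]phenyl}-1-hydroxyethyl)-5-hydroxy-7-methoxy-2,2-dimethyl-2H-chromen-6-yl]ethanone F2.
- Dehydration with pyridinium p-toluenesulfonate in warm toluene, possible only towards the methyl group, returns to the route at 10.
- The weak point of this detour is ionisation of the tertiary propargylic ether by the Lewis acid.

**Step 7.** Hydrogen may add to the ring alkene as well or across the diene in the 1,4 sense. Face selection may also be poor, because the alkene carries no coordinating group and both substituents are large.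
Fallback: from 10, hydrogenate the terminal alkene without a chiral ligand using RhCl(PPh3)3 and H2 (benzene, rt), which reduces the less substituted alkene. This gives the racemic silyl ether 1-{3-[1-{2,6-dimethoxy-4-[tri(propan-2-yl)silyloxy]phenyl}ethyl]-5-hydroxy-7-methoxy-2,2-dimethyl-2H-chromen-6-yl}ethanone F3. Preparative chromatography on a polysaccharide chiral stationary phase then separates the enantiomers, and the S enantiomer re-enters the route as 11.

**Step 4.** Formylation may be slow because the phenoxide is tied up in the acetyl chelate and the reacting carbon lies next to the bulky tertiary ether. Hydroxymethylation of the acetyl methyl group may compete.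
Fallback: from 3, install the vinyl group by halogenation and cross-coupling before ring C is present.
- Iodination ortho to the hydrogen-bonded hydroxyl (N-iodosuccinimide, cat. CF3CO2H, MeCN, 0 °C) should give 1-[2-hydroxy-3-iodo-6-methoxy-4-(2-methylbut-3-yn-2-yloxy)phenyl]ethanone F4.
- Stille coupling with tributyl(vinyl)stannane (Pd(PPh3)4, toluene, 80 °C) gives 1-[3-ethenyl-2-hydroxy-6-methoxy-4-(2-methylbut-3-yn-2-yloxy)phenyl]ethanone F5.
- Sonogashira coupling of F5 with 5 under the conditions of step 3 rejoins the route at 9 and also bypasses step 5.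

**Step 3.** Oxidative addition into the electron-rich bromide with two ortho methoxy groups may be slow. Oxidative homocoupling of the alkyne would then take over, and heating to compensate risks Claisen rearrangement of 3.
Fallback: from 5, exchange the halogen by aromatic Finkelstein reaction (NaI, CuI, N,N'-dimethylethylenediamine, dioxane, 110 °C) to (4-iodo-3,5-dimethoxyphenoxy)tri(propan-2-yl)silane F6. Coupling F6 with 3 at room temperature (PdCl2(PPh3)2, CuI, Et3N) rejoins the route at 6.

**Step 9.** Condensation at the crowded ortho carbon of ring C may be slow, so self-condensation of the enal or attack at C8 of ring A may take over.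
Fallback: from 12, alkylate the ring-C hydroxyl with 2 (K2CO3, KI, CuCl2·2H2O cat., acetone, 50 °C; the hydrogen-bonded ring-A hydroxyl does not react). This gives 1-{3-[(1S)-1-[2,6-dimethoxy-4-(2-methylbut-3-yn-2-yloxy)phenyl]ethyl]-5-hydroxy-7-methoxy-2,2-dimethyl-2H-chromen-6-yl}ethanone F7. Heating F7 in xylene at 140 °C (Claisen rearrangement, hydrogen shift, oxa-6π closure) gives 15.

## Further compounds

F1 | step 6 | 1-[3-{2,6-dimethoxy-4-[tri(propan-2-yl)silyloxy]benzoyl}-5-hydroxy-7-methoxy-2,2-dimethyl-2H-chromen-6-yl]ethanone | COc1cc2c(c(O)c1C(C)=O)C=C(C(=O)c1c(OC)cc(O[Si](C(C)C)(C(C)C)C(C)C)cc1OC)C(C)(C)O2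
F2 | step 6 | 1-[3-(1-{2,6-dimethoxy-4-[tri(propan-2-yl)silyloxy]phenyl}-1-hydroxyethyl)-5-hydroxy-7-methoxy-2,2-dimethyl-2H-chromen-6-yl]ethanone (racemic) | COc1cc2c(c(O)c1C(C)=O)C=C(C(C)(O)c1c(OC)cc(O[Si](C(C)C)(C(C)C)C(C)C)cc1OC)C(C)(C)O2
F3 | step 7 | 1-{3-[1-{2,6-dimethoxy-4-[tri(propan-2-yl)silyloxy]phenyl}ethyl]-5-hydroxy-7-methoxy-2,2-dimethyl-2H-chromen-6-yl}ethanone (racemic) | COc1cc2c(c(O)c1C(C)=O)C=C(C(C)c1c(OC)cc(O[Si](C(C)C)(C(C)C)C(C)C)cc1OC)C(C)(C)O2
F4 | step 4 | 1-[2-hydroxy-3-iodo-6-methoxy-4-(2-methylbut-3-yn-2-yloxy)phenyl]ethanone | COc1cc(OC(C)(C)C#C)c(I)c(O)c1C(C)=O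
F5 | step 4 | 1-[3-ethenyl-2-hydroxy-6-methoxy-4-(2-methylbut-3-yn-2-yloxy)phenyl]ethanone | COc1cc(OC(C)(C)C#C)c(C=C)c(O)c1C(C)=O
F6 | step 3 | (4-iodo-3,5-dimethoxyphenoxy)tri(propan-2-yl)silane | COc1cc(O[Si](C(C)C)(C(C)C)C(C)C)cc(OC)c1I
F7 | step 9 | 1-{3-[(1S)-1-[2,6-dimethoxy-4-(2-methylbut-3-yn-2-yloxy)phenyl]ethyl]-5-hydroxy-7-methoxy-2,2-dimethyl-2H-chromen-6-yl}ethanone | COc1cc2c(c(O)c1C(C)=O)C=C([C@H](C)c1c(OC)cc(OC(C)(C)C#C)cc1OC)C(C)(C)O2
A1 | alternative 1 | 3-[1-(5,7-dimethoxy-2,2-dimethyl-2H-chromen-6-yl)ethyl]-5-hydroxy-7-methoxy-2,2-dimethyl-4-oxochroman-6-carbonitrile (single diastereomer as drawn) | CC1(C)Oc2cc(OC)c(C#N)c(O)c2C(=O)[C@H]1[C@H](C)c1c(OC)cc2c(c1OC)C=CC(C)(C)O2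
A2 | alternative 1 | 4-{[(3Z)-4-(5,7-dimethoxy-2,2-dimethyl-2H-chromen-6-yl)-2-methylpent-3-en-2-yl]oxy}-3-formyl-2-hydroxy-6-methoxybenzonitrile | COc1cc(OC(C)(C)/C=C(/C)c2c(OC)cc3c(c2OC)C=CC(C)(C)O3)c(C=O)c(O)c1C#N
A3 | alternative 2 | 1-{3-[1-(5,7-dimethoxy-2,2-dimethyl-2H-chromen-6-yl)ethylidene]-4-hydroxy-7-methoxy-5-(methoxymethoxy)-2,2-dimethylchroman-6-yl}ethanone (aryl cis to C4, single enantiomer as drawn) | CC1(C)Oc2cc(OC)c(C(C)=O)c(OCOC)c2[C@@H](O)/C1=C(/C)c1c(OC)cc2c(c1OC)C=CC(C)(C)O2
A4 | alternative 2 | 3-acetyl-4-methoxy-2-(methoxymethoxy)-6-[(2-methylpent-3-yn-2-yl)oxy]benzaldehyde | COCOc1c(C=O)c(OC(C)(C)C#CC)cc(OC)c1C(C)=O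
A5 | alternative 2 | (5,7-dimethoxy-2,2-dimethyl-2H-chromen-6-yl)boronic acid | COc1cc2OC(C)(C)C=Cc2c(OC)c1B(O)O
A6 | alternative 3 | 4-[(1S)-1-(6-acetyl-5-hydroxy-7-methoxy-2,2-dimethyl-2H-chromen-3-yl)ethyl]-3,5-dimethoxyphenyl 2,2-dimethylpropanoate | COc1cc2c(c(O)c1C(C)=O)C=C([C@H](C)c1c(OC)cc(OC(=O)C(C)(C)C)cc1OC)C(C)(C)O2
A7 | alternative 3 | 4-[(2S,3E)-4-(3-acetyl-2,6-dihydroxy-4-methoxyphenyl)but-3-en-2-yl]-3,5-dimethoxyphenyl 2,2-dimethylpropanoate | COc1cc(O)c(/C=C/[C@H](C)c2c(OC)cc(OC(=O)C(C)(C)C)cc2OC)c(O)c1C(C)=O
A8 | alternative 3 | 2,2-dimethoxypropane | COC(C)(C)OC
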